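**Retrosynthetic overview**
1. The aryl ether at C11–O is made last from diol 23 and scopoletin 24 (Mitsunobu). The C3 alcohol comes from the C3 ketone, and the C4 gem-dimethyl group and trans C5–H come from the 4-en-3-one 19 by reductive methylation.
2. Ring B is closed on the monocyclic ring-A trifluoroborate 14 in one operation: a C5 radical adds to vinyltriphenylphosphonium (C6–C7), the adduct becomes an ylide, and the ylide olefinates the C8 methyl ketone. This forms C5–C6 and C7=C8.
3. Enabling feature: the isolated trisubstituted C7=C8 alkene of ring B is a carbonyl-olefination retron (C8 with its methyl C12 is a methyl ketone on C9). C5, two bonds away through C6H2, is the ring-fusion carbon β to the C3 carbonyl of ring A, and C5 and C8 are 1,4-related through C10–C9, so a two-carbon unit closes a six-membered ring. The C3 ketone lets C5 be borylated beforehand and reset afterwards.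
4. The C9/C10 pair comes from an iridium-catalysed branched allylation of the α′-enolate of vinylogous ester 7 with carbonate 3; ring A comes from 2-methylcyclohexane-1,3-dione.
5. Ring order: ring A (bought), ring B (step 10), coumarin attached last.

Key step: step 10

Assumption: the (Sa,S,S)-phosphoramidite in step 5 is taken to give the (R)-configured allylic carbon and the (6R) quaternary centre of 9; if the sense at the allylic carbon is opposite, the antipodal ligand is used.

Drimane numbering (C1–C12) is used in the explanations.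

Step 1
Reactants: 1 (E)-but-2-ene-1,4-diol
Product: 2 (E)-4-[(triisopropylsilyl)oxy]but-2-en-1-ol
Conditions: i-Pr3SiCl (1 equiv), imidazole, 1 (3 equiv), CH2Cl2, 0 °C
Reagents that add atoms: chlorotriisopropylsilane CC(C)[Si](Cl)(C(C)C)C(C)C
Why: Silyl ether formation on a symmetrical diol used in excess should give mainly the mono-ether.

Step 2
Reactants: 2 (E)-4-[(triisopropylsilyl)oxy]but-2-en-1-ol
Product: 3 methyl (E)-4-[(triisopropylsilyl)oxy]but-2-en-1-yl carbonate
Conditions: ClCO2Me, pyridine, CH2Cl2, 0 °C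
Reagents that add atoms: methyl chloroformate COC(=O)Cl
Why: Acylation of the primary allylic alcohol gives the carbonate leaving group needed for the allyl-iridium chemistry of step 5.

Step 3
Reactants: 4 2-methylcyclohexane-1,3-dione
Product: 5 3-isobutoxy-2-methylcyclohex-2-en-1-one
Conditions: i-BuOH, TsOH·H2O (cat.), toluene, reflux (Dean–Stark)
Reagents that add atoms: 2-methylpropan-1-ol CC(C)CO
Why: Acid-catalysed enol etherification of a cyclic 1,3-dione with removal of water gives the vinylogous ester that differentiates C3 from C5.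

Step 4
Reactants: 5 3-isobutoxy-2-methylcyclohex-2-en-1-one
Product: 7 3-isobutoxy-2,6-dimethylcyclohex-2-en-1-one, via lithium dienolate 6 (not isolated)
Conditions: LiN(i-Pr)2, THF, −78 °C; then MeI
Reagents that add atoms: iodomethane CI
Why: Kinetic α′-deprotonation of a vinylogous ester and C-methylation (Stork–Danheiser alkylation) puts the future angular methyl on C10; the racemic centre is erased in step 5.

Step 5
Reactants: 7 3-isobutoxy-2,6-dimethylcyclohex-2-en-1-one and 3 methyl (E)-4-[(triisopropylsilyl)oxy]but-2-en-1-yl carbonate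
Product: 9 (6R)-3-isobutoxy-2,6-dimethyl-6-[(2R)-1-[(triisopropylsilyl)oxy]but-3-en-2-yl]cyclohex-2-en-1-one, via lithium dienolate 8 (not isolated)
Conditions: LiN(SiMe3)2, THF, −78 to 0 °C; then 3, [Ir(cod)Cl]2 (2 mol %), (Sa,S,S)-O,O′-binaphthyl N,N-bis(1-phenylethyl)phosphoramidite (4 mol %, cyclometalated with n-PrNH2), THF, 0 °C to rt
Reagents that add atoms: none
Why: Iridium-catalysed branched-selective asymmetric allylic alkylation of a prochiral cyclic enolate should set C9 by catalyst control at the allyl-iridium terminus and the quaternary C10 by attack of the enolate face that keeps the ring methylene away from the allyl substituent.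

Step 6
Reactants: 9 (6R)-3-isobutoxy-2,6-dimethyl-6-[(2R)-1-[(triisopropylsilyl)oxy]but-3-en-2-yl]cyclohex-2-en-1-one
Product: 11 (4S)-2,4-dimethyl-4-[(2R)-1-[(triisopropylsilyl)oxy]but-3-en-2-yl]cyclohex-2-en-1-one, via allylic alcohol 10 (not isolated)
Conditions: i-Bu2AlH, toluene, −78 °C; then 1 M HCl, THF, 0 °C
Reagents that add atoms: none
Why: Stork–Danheiser reduction–transposition (1,2-hydride addition to the vinylogous ester carbonyl, then acid hydrolysis and β-elimination) gives the enone with C3 as carbonyl and C5 as β-carbon without touching C9 or C10.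

Step 7
Reactants: 11 (4S)-2,4-dimethyl-4-[(2R)-1-[(triisopropylsilyl)oxy]but-3-en-2-yl]cyclohex-2-en-1-one
Product: 12 (4S)-2,4-dimethyl-3-(4,4,5,5-tetramethyl-1,3,2-dioxaborolan-2-yl)-4-[(2R)-1-[(triisopropylsilyl)oxy]but-3-en-2-yl]cyclohexan-1-one (epimer mixture at C2 and C3 of the ring)
Conditions: CuCl (10 mol %), DPEphos (10 mol %), NaOt-Bu (15 mol %), B2pin2, MeOH, THF, rt
Reagents that add atoms: bis(pinacolato)diboron CC1(C)OB(OC1(C)C)B1OC(C)(C)C(C)(C)O1
Why: Copper-catalysed conjugate borylation puts boron on the enone β-carbon C5 and leaves the unactivated vinyl group alone; the new centres at C4 and C5 need no control because both are erased in step 12.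

Step 8
Reactants: 12 (4S)-2,4-dimethyl-3-(4,4,5,5-tetramethyl-1,3,2-dioxaborolan-2-yl)-4-[(2R)-1-[(triisopropylsilyl)oxy]but-3-en-2-yl]cyclohexan-1-one
Product: 13 (3R)-3-[(1S)-1,3-dimethyl-4-oxo-2-(4,4,5,5-tetramethyl-1,3,2-dioxaborolan-2-yl)cyclohexyl]-4-[(triisopropylsilyl)oxy]butan-2-one
Conditions: PdCl2 (10 mol %), CuCl, O2 (1 atm), DMF–H2O (7:1), rt
Reagents that add atoms: water O
Why: Tsuji–Wacker oxidation of the terminal alkene in the Markovnikov sense gives the C8 methyl ketone (C12 is its methyl) only after the enone is gone, so no enone and methyl ketone coexist under base.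

Step 9
Reactants: 13 (3R)-3-[(1S)-1,3-dimethyl-4-oxo-2-(4,4,5,5-tetramethyl-1,3,2-dioxaborolan-2-yl)cyclohexyl]-4-[(triisopropylsilyl)oxy]butan-2-one
Product: 14 potassium [(6S)-2,6-dimethyl-3-oxo-6-[(2R)-3-oxo-1-[(triisopropylsilyl)oxy]butan-2-yl]cyclohexyl]trifluoroborate
Conditions: KHF2 (aq.), MeOH, rt
Reagents that add atoms: potassium hydrogen difluoride [K+].F[H-]F
Why: Fluoride exchange converts the pinacol boronate into the β-trifluoroborato ketone, the oxidisable radical precursor for step 10.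

Step 10
Reactants: 14 potassium [(6S)-2,6-dimethyl-3-oxo-6-[(2R)-3-oxo-1-[(triisopropylsilyl)oxy]butan-2-yl]cyclohexyl]trifluoroborate and 15 ethenyl(triphenyl)phosphonium bromide
Product: 17 (4aS,5R)-1,4a,6-trimethyl-5-{[(triisopropylsilyl)oxy]methyl}-3,4,4a,5,8,8a-hexahydronaphthalen-2(1H)-one (epimer mixture at C1 and C8a), via phosphorus ylide 16 (not isolated)
Conditions: 15 (1.5 equiv), [Ir(dF(CF3)ppy)2(dtbbpy)]PF6 (2 mol %), DMSO, blue LEDs (450 nm), rt, then 40 °C
Reagents that add atoms: none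
Why: Proposed new method: the excited trivalent iridium photocatalyst oxidises the secondary alkyltrifluoroborate to the C5 radical, which adds to the unsubstituted terminus of the vinylphosphonium salt (C5–C6); the divalent iridium state reduces the α-phosphonio radical to ylide 16, which adds 6-exo-trig to the C8 ketone and collapses through the oxaphosphetane to the C7=C8 alkene, closing ring B. The closest known reaction types are the photoredox conjunctive olefination (radical addition to a vinylphosphonium salt, reduction to the ylide, intermolecular Wittig reaction) and the anionic Schweizer vinylphosphonium annulation; new here are the β-keto secondary radical from a trifluoroborate and the ring-closing Wittig reaction on a ketone. C9 and C10 are carried through unchanged, and the new centre at C5 is formed without control on purpose, because it and C4 are erased in step 12 and reset in step 13. The step needs chemoselectivity between the two ketones, which ring size secures (olefination at C3 would give a bridgehead alkene, at C8 a cyclohexene), and the alkene position is fixed at C7=C8 because the carbonyl carbon becomes the alkene carbon.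

Step 11
Reactants: 17 (4aS,5R)-1,4a,6-trimethyl-5-{[(triisopropylsilyl)oxy]methyl}-3,4,4a,5,8,8a-hexahydronaphthalen-2(1H)-one
Product: 18 (4aS,5R)-1,4a,6-trimethyl-5-{[(triisopropylsilyl)oxy]methyl}-2-[(trimethylsilyl)oxy]-3,4,4a,5,8,8a-hexahydronaphthalene (epimer mixture at C8a)
Conditions: Me3SiOTf, Et3N, CH2Cl2, 0 °C to rt (equilibrating)
Reagents that add atoms: trimethylsilyl trifluoromethanesulfonate C[Si](C)(C)OS(=O)(=O)C(F)(F)F
Why: Silylation under equilibrating conditions should favour the more substituted C3=C4 silyl enol ether.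

Step 12
Reactants: 18 (4aS,5R)-1,4a,6-trimethyl-5-{[(triisopropylsilyl)oxy]methyl}-2-[(trimethylsilyl)oxy]-3,4,4a,5,8,8a-hexahydronaphthalene
Product: 19 (4aR,5R)-1,4a,6-trimethyl-5-{[(triisopropylsilyl)oxy]methyl}-4,4a,5,8-tetrahydronaphthalen-2(3H)-one
Conditions: Pd(OAc)2 (1.1 equiv), MeCN, rt
Reagents that add atoms: none
Why: Saegusa–Ito oxidation (palladium enolate, β-hydride elimination of the C5 hydrogen) gives the C4=C5 enone and makes the C4/C5 epimer mixture converge to one compound.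

Step 13
Reactants: 19 (4aR,5R)-1,4a,6-trimethyl-5-{[(triisopropylsilyl)oxy]methyl}-4,4a,5,8-tetrahydronaphthalen-2(3H)-one
Product: 21 (4aS,5R,8aR)-1,1,4a,6-tetramethyl-5-{[(triisopropylsilyl)oxy]methyl}-3,4,4a,5,8,8a-hexahydronaphthalen-2(1H)-one, via lithium enolate 20 (not isolated)
Conditions: Li, NH3 (l), THF, t-BuOH (1 equiv), −78 °C; isoprene; then MeI, −78 to −33 °C
Reagents that add atoms: iodomethane CI
Why: Stork reductive alkylation (dissolving-metal reduction of the enone, then C-methylation of the regiodefined enolate) should set the trans ring fusion by axial protonation of C5 anti to the angular methyl and install the C4 gem-dimethyl group, while the isolated C7=C8 alkene is not reduced.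

Step 14
Reactants: 21 (4aS,5R,8aR)-1,1,4a,6-tetramethyl-5-{[(triisopropylsilyl)oxy]methyl}-3,4,4a,5,8,8a-hexahydronaphthalen-2(1H)-one
Product: 22 (2R,4aS,5R,8aR)-1,1,4a,6-tetramethyl-5-{[(triisopropylsilyl)oxy]methyl}-1,2,3,4,4a,5,8,8a-octahydronaphthalen-2-ol
Conditions: LiBH(s-Bu)3 (L-Selectride), THF, −78 °C; then H2O
Reagents that add atoms: none
Why: The bulky hydride should attack the 4,4-dimethyl-3-ketone of the trans-decalin from the equatorial direction and give the axial 3α alcohol (substrate control).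

Step 15
Reactants: 22 (2R,4aS,5R,8aR)-1,1,4a,6-tetramethyl-5-{[(triisopropylsilyl)oxy]methyl}-1,2,3,4,4a,5,8,8a-octahydronaphthalen-2-ol
Product: 23 (2R,4aS,5R,8aR)-5-(hydroxymethyl)-1,1,4a,6-tetramethyl-1,2,3,4,4a,5,8,8a-octahydronaphthalen-2-ol
Conditions: Bu4NF, THF, rt
Reagents that add atoms: none
Why: Fluoride cleaves the silyl ether and frees the primary C11 alcohol.

Step 16
Reactants: 23 (2R,4aS,5R,8aR)-5-(hydroxymethyl)-1,1,4a,6-tetramethyl-1,2,3,4,4a,5,8,8a-octahydronaphthalen-2-ol and 24 scopoletin (7-hydroxy-6-methoxy-2H-chromen-2-one)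
Product: 25 7-{[(1R,4aR,6R,8aS)-6-hydroxy-2,5,5,8a-tetramethyl-1,4,4a,5,6,7,8,8a-octahydronaphthalen-1-yl]methoxy}-6-methoxy-2H-chromen-2-one (target)
Conditions: PPh3, i-PrO2CN=NCO2i-Pr (DIAD), THF, 0 °C to rt
Reagents that add atoms: none
Why: Mitsunobu etherification of the acidic coumarin phenol should take place at the primary C11 alcohol only, because the axial secondary C3 alcohol next to the gem-dimethyl carbon is too hindered, and no stereocentre is involved.

**Compound list**
1 | (E)-but-2-ene-1,4-diol | OC/C=C/CO | starting material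
2 | (E)-4-[(triisopropylsilyl)oxy]but-2-en-1-ol | CC(C)[Si](C(C)C)(C(C)C)OC/C=C/CO | intermediate
3 | methyl (E)-4-[(triisopropylsilyl)oxy]but-2-en-1-yl carbonate | COC(=O)OC/C=C/CO[Si](C(C)C)(C(C)C)C(C)C | intermediate
4 | 2-methylcyclohexane-1,3-dione | CC1C(=O)CCCC1=O | starting material
5 | 3-isobutoxy-2-methylcyclohex-2-en-1-one | CC(C)COC1=C(C)C(=O)CCC1 | intermediate
6 | lithium 5-isobutoxy-6-methylcyclohexa-1,5-dien-1-olate (not isolated) | [Li+].[O-]C1=CCCC(OCC(C)C)=C1C | intermediate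
7 | 3-isobutoxy-2,6-dimethylcyclohex-2-en-1-one (racemic) | CC(C)COC1=C(C)C(=O)C(C)CC1 | intermediate
8 | lithium 5-isobutoxy-2,6-dimethylcyclohexa-1,5-dien-1-olate (not isolated) | [Li+].[O-]C1=C(C)CCC(OCC(C)C)=C1C | intermediate
9 | (6R)-3-isobutoxy-2,6-dimethyl-6-[(2R)-1-[(triisopropylsilyl)oxy]but-3-en-2-yl]cyclohex-2-en-1-one | CC(C)[Si](C(C)C)(C(C)C)OC[C@H](C=C)[C@@]1(C)CCC(OCC(C)C)=C(C)C1=O | intermediate
10 | (6R)-3-isobutoxy-2,6-dimethyl-6-[(2R)-1-[(triisopropylsilyl)oxy]but-3-en-2-yl]cyclohex-2-en-1-ol (not isolated) | CC(C)[Si](C(C)C)(C(C)C)OC[C@H](C=C)[C@@]1(C)CCC(OCC(C)C)=C(C)C1O | intermediate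
11 | (4S)-2,4-dimethyl-4-[(2R)-1-[(triisopropylsilyl)oxy]but-3-en-2-yl]cyclohex-2-en-1-one | CC(C)[Si](C(C)C)(C(C)C)OC[C@H](C=C)[C@@]1(C)CCC(=O)C(C)=C1 | intermediate
12 | (4S)-2,4-dimethyl-3-(4,4,5,5-tetramethyl-1,3,2-dioxaborolan-2-yl)-4-[(2R)-1-[(triisopropylsilyl)oxy]but-3-en-2-yl]cyclohexan-1-one | CC(C)[Si](C(C)C)(C(C)C)OC[C@H](C=C)[C@@]1(C)CCC(=O)C(C)C1B1OC(C)(C)C(C)(C)O1 | intermediate
13 | (3R)-3-[(1S)-1,3-dimethyl-4-oxo-2-(4,4,5,5-tetramethyl-1,3,2-dioxaborolan-2-yl)cyclohexyl]-4-[(triisopropylsilyl)oxy]butan-2-one | CC(C)[Si](C(C)C)(C(C)C)OC[C@H](C(C)=O)[C@@]1(C)CCC(=O)C(C)C1B1OC(C)(C)C(C)(C)O1 | intermediate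
14 | potassium [(6S)-2,6-dimethyl-3-oxo-6-[(2R)-3-oxo-1-[(triisopropylsilyl)oxy]butan-2-yl]cyclohexyl]trifluoroborate | CC(C)[Si](C(C)C)(C(C)C)OC[C@H](C(C)=O)[C@@]1(C)CCC(=O)C(C)C1[B-](F)(F)F.[K+] | intermediate
15 | ethenyl(triphenyl)phosphonium bromide | C=C[P+](c1ccccc1)(c1ccccc1)c1ccccc1.[Br-] | starting material
16 | (3R)-3-[(1S)-1,3-dimethyl-4-oxo-2-[2-(triphenyl-λ5-phosphanylidene)ethyl]cyclohexyl]-4-[(triisopropylsilyl)oxy]butan-2-one (not isolated) | CC(C)[Si](C(C)C)(C(C)C)OC[C@H](C(C)=O)[C@@]1(C)CCC(=O)C(C)C1CC=P(c1ccccc1)(c1ccccc1)c1ccccc1 | intermediate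
17 | (4aS,5R)-1,4a,6-trimethyl-5-{[(triisopropylsilyl)oxy]methyl}-3,4,4a,5,8,8a-hexahydronaphthalen-2(1H)-one | CC(C)[Si](C(C)C)(C(C)C)OC[C@@H]1C(C)=CCC2C(C)C(=O)CC[C@]12C | intermediate
18 | (4aS,5R)-1,4a,6-trimethyl-5-{[(triisopropylsilyl)oxy]methyl}-2-[(trimethylsilyl)oxy]-3,4,4a,5,8,8a-hexahydronaphthalene | CC(C)[Si](C(C)C)(C(C)C)OC[C@@H]1C(C)=CCC2C(C)=C(O[Si](C)(C)C)CC[C@]12C | intermediate
19 | (4aR,5R)-1,4a,6-trimethyl-5-{[(triisopropylsilyl)oxy]methyl}-4,4a,5,8-tetrahydronaphthalen-2(3H)-one | CC(C)[Si](C(C)C)(C(C)C)OC[C@@H]1C(C)=CCC2=C(C)C(=O)CC[C@]12C | intermediate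
20 | lithium (4aS,5R,8aR)-1,4a,6-trimethyl-5-{[(triisopropylsilyl)oxy]methyl}-3,4,4a,5,8,8a-hexahydronaphthalen-2-olate (not isolated) | [Li+].CC(C)[Si](C(C)C)(C(C)C)OC[C@@H]1C(C)=CC[C@H]2C(C)=C([O-])CC[C@]12C | intermediate
21 | (4aS,5R,8aR)-1,1,4a,6-tetramethyl-5-{[(triisopropylsilyl)oxy]methyl}-3,4,4a,5,8,8a-hexahydronaphthalen-2(1H)-one | CC(C)[Si](C(C)C)(C(C)C)OC[C@@H]1C(C)=CC[C@H]2C(C)(C)C(=O)CC[C@]12C | intermediate
22 | (2R,4aS,5R,8aR)-1,1,4a,6-tetramethyl-5-{[(triisopropylsilyl)oxy]methyl}-1,2,3,4,4a,5,8,8a-octahydronaphthalen-2-ol | CC(C)[Si](C(C)C)(C(C)C)OC[C@@H]1C(C)=CC[C@H]2C(C)(C)[C@H](O)CC[C@]12C | intermediate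
23 | (2R,4aS,5R,8aR)-5-(hydroxymethyl)-1,1,4a,6-tetramethyl-1,2,3,4,4a,5,8,8a-octahydronaphthalen-2-ol | OC[C@@H]1C(C)=CC[C@H]2C(C)(C)[C@H](O)CC[C@]12C | intermediate
24 | scopoletin (7-hydroxy-6-methoxy-2H-chromen-2-one) | COc1cc2ccc(=O)oc2cc1O | starting material
25 | 7-{[(1R,4aR,6R,8aS)-6-hydroxy-2,5,5,8a-tetramethyl-1,4,4a,5,6,7,8,8a-octahydronaphthalen-1-yl]methoxy}-6-methoxy-2H-chromen-2-one | COc1cc2ccc(=O)oc2cc1OC[C@@H]1C(C)=CC[C@H]2C(C)(C)[C@H](O)CC[C@]12C | target

**Step count**
Total: 16 steps. Longest linear sequence: 14 steps (steps 3 to 16, from 4); steps 1 and 2 are a two-step branch that joins at step 5.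

**Steps most likely to fail**

Step 10 (Proposed new method). The hindered secondary radical may be reduced or abstract hydrogen faster than it adds to the vinylphosphonium salt, the ylide may be protonated before it closes the ring, and enolisation of the side-chain ketone may erode the C9 configuration. The fallback makes the two bonds in separate, known steps; it sets out from 9 and comes back at 19, so that steps 6 to 12 are bypassed. Tsuji–Wacker oxidation of 9 (PdCl2, CuCl, O2, DMF–H2O) should give the methyl ketone (6R)-3-isobutoxy-2,6-dimethyl-6-[(2R)-3-oxo-1-[(triisopropylsilyl)oxy]butan-2-yl]cyclohex-2-en-1-one F1. Methylenation with Ph3P=CH2, to which the vinylogous ester carbonyl is inert, should give the isopropenyl compound (6R)-3-isobutoxy-2,6-dimethyl-6-[(2R)-3-methyl-1-[(triisopropylsilyl)oxy]but-3-en-2-yl]cyclohex-2-en-1-one F2. Stork–Danheiser addition of allylmagnesium bromide with CeCl3 followed by 1 M HCl forms C5–C6 and should give the dienone (4R)-2,4-dimethyl-4-[(2R)-3-methyl-1-[(triisopropylsilyl)oxy]but-3-en-2-yl]-3-(prop-2-en-1-yl)cyclohex-2-en-1-one F3. Ring-closing metathesis with (H2IMes)(PCy3)Cl2Ru=CHPh (second-generation Grubbs catalyst) in CH2Cl2 at 40 °C forms C7=C8 and should give 19.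

Step 5. The enolate may attack with poor facial selectivity at the tetrasubstituted carbon, or the allyl unit may be delivered in the linear sense. The fallback sets the two centres with two independent catalysts; it sets out from 7 and comes back at 9. O-Acylation of the enolate of 7 (LiN(SiMe3)2, allyl chloroformate) gives the enol carbonate prop-2-en-1-yl 5-isobutoxy-2,6-dimethylcyclohexa-1,5-dien-1-yl carbonate F4. Decarboxylative asymmetric allylation with Pd2(dba)3 and (R)-t-BuPHOX should give (6R)-3-isobutoxy-2,6-dimethyl-6-(prop-2-en-1-yl)cyclohex-2-en-1-one F5, which fixes C10. Oxidative cleavage (OsO4 cat., NaIO4, 2,6-lutidine, dioxane–H2O) gives the aldehyde 2-[(1R)-4-isobutoxy-1,3-dimethyl-2-oxocyclohex-3-en-1-yl]acetaldehyde F6. Enamine-catalysed α-hydroxymethylation (α,α-diphenylprolinol trimethylsilyl ether of the enantiomer that gives the (R) centre, aqueous formaldehyde, pH 7 buffer, toluene) should set C9 and give (2R)-3-hydroxy-2-[(1R)-4-isobutoxy-1,3-dimethyl-2-oxocyclohex-3-en-1-yl]propanal F7. Silylation (i-Pr3SiOTf, 2,6-lutidine) gives (2R)-2-[(1R)-4-isobutoxy-1,3-dimethyl-2-oxocyclohex-3-en-1-yl]-3-[(triisopropylsilyl)oxy]propanal F8, and methylenation of the aldehyde with Ph3P=CH2 gives 9.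

Step 11. Enolisation may go toward the less hindered C2 instead of C4, because the C3=C4 enol ether is strained against the substituents on C5, and the wrong enone would follow in step 12. The fallback uses halogenation and elimination instead of enol-ether oxidation; it sets out from 17 and comes back at 19. α-Bromination with CuBr2 (EtOAc–CHCl3, reflux) at the more substituted α-carbon should give (4aR,5R)-1-bromo-1,4a,6-trimethyl-5-{[(triisopropylsilyl)oxy]methyl}-3,4,4a,5,8,8a-hexahydronaphthalen-2(1H)-one F9, and dehydrobromination (Li2CO3, LiBr, DMF, 120 °C) should give the conjugated enone 19.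

Further compounds
F1 | step 10 | (6R)-3-isobutoxy-2,6-dimethyl-6-[(2R)-3-oxo-1-[(triisopropylsilyl)oxy]butan-2-yl]cyclohex-2-en-1-one | CC(C)[Si](C(C)C)(C(C)C)OC[C@H](C(C)=O)[C@@]1(C)CCC(OCC(C)C)=C(C)C1=O
F2 | step 10 | (6R)-3-isobutoxy-2,6-dimethyl-6-[(2R)-3-methyl-1-[(triisopropylsilyl)oxy]but-3-en-2-yl]cyclohex-2-en-1-one | CC(C)[Si](C(C)C)(C(C)C)OC[C@H](C(C)=C)[C@@]1(C)CCC(OCC(C)C)=C(C)C1=O
F3 | step 10 | (4R)-2,4-dimethyl-4-[(2R)-3-methyl-1-[(triisopropylsilyl)oxy]but-3-en-2-yl]-3-(prop-2-en-1-yl)cyclohex-2-en-1-one | CC(C)[Si](C(C)C)(C(C)C)OC[C@H](C(C)=C)[C@@]1(C)CCC(=O)C(C)=C1CC=C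
F4 | step 5 | prop-2-en-1-yl 5-isobutoxy-2,6-dimethylcyclohexa-1,5-dien-1-yl carbonate | C=CCOC(=O)OC1=C(C)CCC(OCC(C)C)=C1C
F5 | step 5 | (6R)-3-isobutoxy-2,6-dimethyl-6-(prop-2-en-1-yl)cyclohex-2-en-1-one | C=CC[C@@]1(C)CCC(OCC(C)C)=C(C)C1=O
F6 | step 5 | 2-[(1R)-4-isobutoxy-1,3-dimethyl-2-oxocyclohex-3-en-1-yl]acetaldehyde | O=CC[C@@]1(C)CCC(OCC(C)C)=C(C)C1=O
F7 | step 5 | (2R)-3-hydroxy-2-[(1R)-4-isobutoxy-1,3-dimethyl-2-oxocyclohex-3-en-1-yl]propanal | OC[C@H](C=O)[C@@]1(C)CCC(OCC(C)C)=C(C)C1=O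
F8 | step 5 | (2R)-2-[(1R)-4-isobutoxy-1,3-dimethyl-2-oxocyclohex-3-en-1-yl]-3-[(triisopropylsilyl)oxy]propanal | CC(C)[Si](C(C)C)(C(C)C)OC[C@H](C=O)[C@@]1(C)CCC(OCC(C)C)=C(C)C1=O
F9 | step 11 | (4aR,5R)-1-bromo-1,4a,6-trimethyl-5-{[(triisopropylsilyl)oxy]methyl}-3,4,4a,5,8,8a-hexahydronaphthalen-2(1H)-one | CC(C)[Si](C(C)C)(C(C)C)OC[C@@H]1C(C)=CCC2C(C)(Br)C(=O)CC[C@]12C
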